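If the two nucleophiles and solvolysis compete for one intermediate, target over solvolysis product rises in step with c(first nucleophile). I therefore read the crossing concentration, the c(first nucleophile) at which target and solvolysis product form equally fast: the charged c(first nucleophile) times solvolysis product over target gave 0.239 M from Friday's last reading and 0.236 M from Sunday's.

| flask | substrate | first nucleophile | second nucleophile | protic impurity | remark | time |
|---|---|---|---|---|---|---|
| Sunday's | 0.050 M | 1.3 equiv | 0.67 equiv | 2.5 mM | run made earlier |  |
| Friday's | 0.10 M | 1.3 equiv | 1 equiv | 2.5 mM | run made earlier |  |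
| grey | 0.050 M | 1.30 equiv | 1.00 equiv | 2.50 mM |  | 12 min |
| red | 0.050 M | 2.60 equiv | 1.00 equiv | 2.50 mM |  | 12 min |

| run | time / min | other capture product / % | target / % | substrate / % | solvolysis product / % |
|---|---|---|---|---|---|
| Sunday's | 1.33 | 0 | 2.5 | 84.7 | 10.9 |
| Sunday's | 3.00 | 2.7 | 5.9 | 70.1 | 21.7 |
| Sunday's | 4.00 | 3.1 | 6.9 | 61.4 | 26.3 |
| Sunday's | 6.00 | 3.9 | 10.8 | 48.9 | 34.7 |
| Sunday's | 8.00 | 6.0 | 12.1 | 39.0 | 44.0 |
| Friday's | 0.500 | 1.3 | 2.1 | 94.0 | 3.9 |
| Friday's | 1.00 | 1.5 | 2.3 | 90.5 | 4.9 |
| Friday's | 2.00 | 5.0 | 6.1 | 77.8 | 11.3 |
| Friday's | 4.00 | 4.1 | 12.3 | 62.1 | 18.6 |
| Friday's | 8.00 | 11.5 | 16.6 | 39.0 | 30.5 |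

(each reading ± 1 percentage point)



- which of these there is most of at the end, counted by the substrate in it, grey (solvolysis product / other capture product / target / substrate)
- which of these there is most of at the end, counted by the substrate in it, red (solvolysis product / other capture product / target / substrate)
- amount of the one of these that there is most of at the end, in percent of the substrate charged, grey
- amount of the one of these that there is most of at the end, in percent of the substrate charged, red

Sunday's and Friday's runs held 39.0% and 39.0% of substrate at 8.00 min, though Friday's began at twice the concentration. So I took the loss of substrate as first order, the rate-limiting step, at 0.118 /min, which leaves 24.4% at 12 min. Grey has c(first nucleophile) 0.0650 M and red 0.130 M, and even red's is lower than the crossing, so I expected solvolysis product ahead of target in both flasks. Friday's last reading gave the second nucleophile its own crossing, 0.265 M, and both flasks charge c(second nucleophile) 0.0500 M. Dividing the substrate used by one plus the two ratios of charge to crossing, I reckoned solvolysis product at 51.8% in grey and 43.7% in red, more than the substrate left.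

The forecast, made from the same runs, named solvolysis product in grey at 52% and solvolysis product in red at 44%, on this ground: “This points to rate-limiting ionisation followed by competitive capture of the intermediate.”

The flasks gave solvolysis product in grey at 51.4% and solvolysis product in red at 42.5%.

    substrate → intermediate (k = 0.117 /min)
    first nucleophile + intermediate → target (k = 635 /M/min)
    second nucleophile + intermediate → other capture product (k = 476 /M/min)
    intermediate → solvolysis product (k = 129 /min)
    first nucleophile + protic impurity → quenched reagent (k = 67.6 /M/min)
    intermediate → side product (k = 0.231 /min)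
    target → over-reaction product (k = 0.00464 /min)

In grey at 12.0 min the intermediate passed into solvolysis product 3.7 times as fast as into target, and the crossing over grey's charged c(first nucleophile) is 3.68. A neighbouring flask, grey with 5.20 equiv of first nucleophile, has c(first nucleophile) 0.260 M, higher than the crossing, and there target held most at 12.0 min, 37.0% against 31.4% of solvolysis product.

The runs come from a simulation from invented constants.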